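**Plan**

- Ring numbering of the target: C1(=O), C2(OH), C3(docosyl), C4(=O), C5(OMe), C6(H). The first cut is the C2–OH bond, traced back to an oxirane spanning C2 and C3; its C2–O and C3–O bonds come from nucleophilic epoxidation of the C2=C3 bond of 2-docosyl-6-methoxy-1,4-benzoquinone.
- The enabling feature is the C5 methoxyl on the quinone ring: it makes C5=C6 an enol ether and C1=O a vinylogous ester, so C2=C3–C4=O is the only electron-poor enone and the unsubstituted C2 its β-carbon.
- Earlier cuts: the C1 carbonyl oxygen (para-quinone back to 2-docosyl-6-methoxyphenol, whose OH is the C4 oxygen), then the side chain at C2'–C3' (acetylide plus 1-bromoicosane) and at C1'–C2' (o-vanillin aldehyde plus one carbon).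
- Forward: the arene is bought; the chain is assembled C1 + C1 + C20 and saturated with loss of the benzyl group; the ring is oxidised to the para-quinone; the oxirane ring is closed and then opened to the hydroxyquinone.
- Stereochemistry: the target has none; the two oxirane centres are cis by ring fusion, racemic, and are erased in the last step.

Key step: step 6

Remark: ring atoms keep the target numbering given above in every intermediate, whatever locants the systematic name uses; the oxirane is planned as a racemate and drawn as one enantiomer.

**Step 1**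
Reactants: 1 o-vanillin (2-hydroxy-3-methoxybenzaldehyde)
Product: 2 2-(benzyloxy)-3-methoxybenzaldehyde
Conditions: BnBr, K2CO3, DMF, rt
Reagents that add atoms: benzyl bromide, BrCc1ccccc1
Why: Williamson etherification, in which the carbonate-generated phenoxide displaces bromide from benzyl bromide (SN2) and the aldehyde is untouched, masks the phenol for the basic steps that follow.

**Step 2**
Reactants: 2 2-(benzyloxy)-3-methoxybenzaldehyde
Product: 3 2-(benzyloxy)-1-ethynyl-3-methoxybenzene
Conditions: dimethyl (1-diazo-2-oxopropyl)phosphonate, K2CO3, MeOH/THF, 0 °C to rt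
Reagents that add atoms: dimethyl (1-diazo-2-oxopropyl)phosphonate, COP(=O)(OC)C(=[N+]=[N-])C(C)=O
Why: Seyferth–Gilbert homologation in its Ohira–Bestmann form, in which methanolysis of the reagent gives the diazomethylphosphonate anion that olefinates the non-enolisable aryl aldehyde to a diazoalkene, which loses N2 and rearranges by 1,2-hydride shift to the terminal alkyne.

**Step 3**
Reactants: 3 2-(benzyloxy)-1-ethynyl-3-methoxybenzene; 4 1-bromoicosane
Product: 6 2-(benzyloxy)-1-(docos-1-yn-1-yl)-3-methoxybenzene, via lithium acetylide 5 (not isolated)
Conditions: n-BuLi, THF, −78 to 0 °C; then 4, DMPU, 0 °C to rt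
Reagents that add atoms: none
Why: Alkylation of a lithium acetylide, in which the deprotonated terminal alkyne displaces bromide from the unhindered primary bromide by SN2 once DMPU loosens its aggregates, joins the C2 and C20 pieces into the full C22 chain with no stereocentre formed.

**Step 4**
Reactants: 6 2-(benzyloxy)-1-(docos-1-yn-1-yl)-3-methoxybenzene
Product: 7 2-docosyl-6-methoxyphenol
Conditions: H2 (1 atm), 10% Pd/C, EtOAc/EtOH, rt
Reagents that add atoms: none
Why: Heterogeneous catalytic hydrogenation on Pd/C should saturate the alkyne and, in the same operation, hydrogenolyse the benzylic C–O bond to free the phenol, while the methyl ether and the arene are inert.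

**Step 5**
Reactants: 7 2-docosyl-6-methoxyphenol
Product: 8 2-docosyl-6-methoxy-1,4-benzoquinone (2-docosyl-6-methoxycyclohexa-2,5-diene-1,4-dione)
Conditions: O2 (1 atm), Co(salen) (salcomine, divalent cobalt, cat.), DMF/THF, rt
Reagents that add atoms: dioxygen, O=O
Why: Salcomine-catalysed aerobic oxidation of a 2,6-disubstituted phenol, in which the cobalt–superoxo species generates the phenoxyl radical that is oxygenated at the open position para to the phenol oxygen (C1) and collapses to the para-quinone, is well precedented for 2-alkyl-6-methoxyphenols, and the two ortho substituents rule out an ortho-quinone.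

**Step 6**
Reactants: 8 2-docosyl-6-methoxy-1,4-benzoquinone
Product: 9 rac-(1S,6R)-1-docosyl-3-methoxy-7-oxabicyclo[4.1.0]hept-3-ene-2,5-dione (cis-fused C2–C3 oxide of the quinone, one enantiomer drawn)
Conditions: t-BuOOH (in decane), DBU, CH2Cl2, −20 to 0 °C, dark
Reagents that add atoms: tert-butyl hydroperoxide, CC(C)(C)OO
Why: tert-Butylperoxide anion adds in conjugate fashion to C2, the unsubstituted β-carbon of the C2=C3–C4=O enone, and the C3 enolate then displaces tert-butoxide from the proximal peroxide oxygen, so C2–O forms first and C3–O second. This is a Weitz–Scheffer nucleophilic epoxidation of the kind long used on 2-alkyl-1,4-quinones such as 2-methyl-1,4-naphthoquinone. The oxirane ring closes in a 3-exo-tet mode. The two new stereocentres at C2 and C3 are cis because a three-membered ring fused to the six-membered ring allows nothing else, and with achiral substrate and reagents the oxide forms as a racemate. The step needs site selectivity for C2 over C5 and C6 and must stop at the mono-oxide: the C5 methoxyl makes C5=C6 an electron-rich enol ether and C1=O a vinylogous ester, leaving C4=O as the only ketone-like carbonyl and C2 as the only electrophilic CH, while the docosyl group blocks C3.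

**Step 7**
Reactants: 9 rac-(1S,6R)-1-docosyl-3-methoxy-7-oxabicyclo[4.1.0]hept-3-ene-2,5-dione
Product: 10 3-docosyl-2-hydroxy-5-methoxy-1,4-benzoquinone (3-docosyl-2-hydroxy-5-methoxycyclohexa-2,5-diene-1,4-dione)
Conditions: conc. H2SO4, CH2Cl2, 0 °C; then ice-water
Reagents that add atoms: none
Why: Acid-catalysed oxirane-to-hydroxyquinone isomerisation, the classical fate of 2-alkyl quinone oxides such as 2-methyl-1,4-naphthoquinone oxide, should proceed by enolisation of the C1 carbonyl toward C2–H and β-elimination of the protonated oxirane oxygen from C3, so only the C3–O bond breaks, the oxygen stays on C2 as the vinylogous acid, and both stereocentres vanish.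

**Compound list**

1 | o-vanillin (2-hydroxy-3-methoxybenzaldehyde) | COc1cccc(C=O)c1O | starting material
2 | 2-(benzyloxy)-3-methoxybenzaldehyde | COc1cccc(C=O)c1OCc1ccccc1 | intermediate
3 | 2-(benzyloxy)-1-ethynyl-3-methoxybenzene | COc1cccc(C#C)c1OCc1ccccc1 | intermediate
4 | 1-bromoicosane | CCCCCCCCCCCCCCCCCCCCBr | starting material
5 | lithium [2-(benzyloxy)-3-methoxyphenyl]ethynide (lithium acetylide, not isolated) | [Li]C#Cc1cccc(OC)c1OCc1ccccc1 | intermediate
6 | 2-(benzyloxy)-1-(docos-1-yn-1-yl)-3-methoxybenzene | CCCCCCCCCCCCCCCCCCCCC#Cc1cccc(OC)c1OCc1ccccc1 | intermediate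
7 | 2-docosyl-6-methoxyphenol | CCCCCCCCCCCCCCCCCCCCCCc1cccc(OC)c1O | intermediate
8 | 2-docosyl-6-methoxy-1,4-benzoquinone | CCCCCCCCCCCCCCCCCCCCCCC1=CC(=O)C=C(OC)C1=O | intermediate
9 | rac-(1S,6R)-1-docosyl-3-methoxy-7-oxabicyclo[4.1.0]hept-3-ene-2,5-dione (cis-fused oxide, racemic, one enantiomer drawn) | CCCCCCCCCCCCCCCCCCCCCC[C@]12O[C@H]1C(=O)C=C(OC)C2=O | intermediate
10 | 3-docosyl-2-hydroxy-5-methoxy-1,4-benzoquinone | CCCCCCCCCCCCCCCCCCCCCCC1=C(O)C(=O)C=C(OC)C1=O | target

**Summary**

Total step count: 7. Longest linear sequence: 7 steps, from 1 to 10; 4 enters in step 3.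

Steps most likely to fail:

1. Step 6. The peroxide anion (or adventitious hydroxide) may instead add at the methoxyl-bearing C5 and expel methanol, and the sensitive oxide may open or be oxidised further under the basic conditions. The fallback sets out from 8 and returns at 10, bypassing the oxide. Thiele–Winter acetoxylation (Ac2O, cat. H2SO4, rt) should deliver acetate to C2, para to the methoxyl, and give 3-docosyl-5-methoxybenzene-1,2,4-triyl triacetate F1. Methanolysis (K2CO3, MeOH, under argon) would give 3-docosyl-5-methoxybenzene-1,2,4-triol F2, and stirring its solution in air should oxidise it to 10.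

2. Step 7. Strong acid may hydrolyse the methyl enol ether on quenching, or promote acyl migration with ring contraction instead of enolisation. The fallback sets out from 9 and returns at 10 by accepting loss of the methyl group and putting it back selectively. Aqueous NaOH in THF should both isomerise the oxide and saponify the vinylogous ester, giving after acidification 3-docosyl-2,5-dihydroxy-1,4-benzoquinone F3. Acid-catalysed vinylogous esterification (MeOH, cat. H2SO4, reflux) should then methylate the unhindered C5 hydroxyl next to C6–H rather than the C2 hydroxyl shielded by the docosyl chain, giving 10.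

3. Step 3. SN2 attack of the aryl acetylide on the waxy C20 bromide may be sluggish, with competing dehydrobromination and incomplete conversion. The fallback sets out from 2 and returns at 7, building the chain by olefin metathesis instead. Wittig methylenation (methyltriphenylphosphonium bromide, KOt-Bu, THF) would give 2-(benzyloxy)-1-ethenyl-3-methoxybenzene F4. Cross-metathesis with commercial 1-docosene (second-generation Grubbs catalyst (H2IMes)(PCy3)Cl2Ru=CHPh, CH2Cl2, 40 °C) would give 2-(benzyloxy)-1-[(E)-docos-1-en-1-yl]-3-methoxybenzene F5. Hydrogenation under the step 4 conditions then saturates the alkene and removes the benzyl group to give 7.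

**Further compounds**

F1 | step 6 | 3-docosyl-5-methoxybenzene-1,2,4-triyl triacetate | CCCCCCCCCCCCCCCCCCCCCCc1c(OC(C)=O)c(OC(C)=O)cc(OC)c1OC(C)=O
F2 | step 6 | 3-docosyl-5-methoxybenzene-1,2,4-triol | CCCCCCCCCCCCCCCCCCCCCCc1c(O)c(O)cc(OC)c1O
F3 | step 7 | 3-docosyl-2,5-dihydroxy-1,4-benzoquinone | CCCCCCCCCCCCCCCCCCCCCCC1=C(O)C(=O)C=C(O)C1=O
F4 | step 3 | 2-(benzyloxy)-1-ethenyl-3-methoxybenzene | C=Cc1cccc(OC)c1OCc1ccccc1
F5 | step 3 | 2-(benzyloxy)-1-[(E)-docos-1-en-1-yl]-3-methoxybenzene | CCCCCCCCCCCCCCCCCCCC/C=C/c1cccc(OC)c1OCc1ccccc1
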